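C1–C17 is the sphingoid chain (C1 = CH2OH; cyclopropane = C12, C13 and a bridging CH2). C1′–C25′ is the acyl chain.
**Cuts, in retrosynthetic order:** amide N–C1′; C2–N together with C1–C2 (three-component borono-Mannich coupling); C5–C6 (acetylide on a primary triflate); C10–C11 (copper-catalysed alkyl–alkyl coupling); cyclopropane bonds C12–C13 and C12–CH2.
**Enabling feature:** C2 bears nitrogen anti to the C3 hydroxyl. Its other carbon neighbour, C1, is a CH2OH that can arrive as the boron-bound carbon of a styryl group, so C2–C17 is an α-hydroxy aldehyde. The trans-cyclopropane, the only ring, is remote and a spectator.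
**Forward order:** the cyclopropane is closed first. The chain is then joined at C10–C11, at C5–C6 and at C1–C2/C2–N, and the acyl chain is attached last. No other ring forms.
**Stereochemistry:** C13 from (R)-1,2-epoxyhexane (inversion); C12 from the trans-selective ring closure; C3 and C4 from D-erythronolactone; C2 from the C3 hydroxyl during alkenyl transfer; C2′ from a benzyl oxazolidinone auxiliary.
**The 6E alkene** travels as the C6≡C7 alkyne, which outlasts two ozonolyses, and is set at the end by dissolving-metal reduction.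

Key step: step 12

Remark: aldehyde 18 is drawn as the open-chain monomer; it is expected to equilibrate with its hydrate and oligomers, all of which feed the same condensation.

Step 1
Reactants: 1 (R)-1,2-epoxyhexane; 2 triethyl phosphonoacetate
Product: 4 ethyl (1S,2S)-2-butylcyclopropane-1-carboxylate, via lithiated phosphonoacetate 3 (not isolated)
Conditions: 2, n-BuLi, DME, 0 °C; then 1, 130 °C, sealed vessel
Reagents that add atoms: none
Why: Wadsworth–Emmons cyclopropanation: carbanion 3 opens the epoxide at its CH2 end, the phosphoryl group moves from carbon to oxygen, and SN2 3-exo-tet closure expels phosphate with inversion at the former epoxide carbon (future C13, S) and sets ester and butyl trans (future C12, S).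

Step 2
Reactants: 4 ethyl (1S,2S)-2-butylcyclopropane-1-carboxylate
Product: 5 [(1S,2S)-2-butylcyclopropyl]methanol
Conditions: LiAlH4, Et2O, 0 °C; aqueous work-up
Reagents that add atoms: none
Why: Hydride reduction of an ester to the primary alcohol, which leaves an unactivated cyclopropane and both of its stereocentres untouched.

Step 3
Reactants: 5 [(1S,2S)-2-butylcyclopropyl]methanol
Product: 6 (1S,2S)-1-(bromomethyl)-2-butylcyclopropane
Conditions: CBr4, PPh3, CH2Cl2, −20 to 0 °C
Reagents that add atoms: carbon tetrabromide, BrC(Br)(Br)Br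
Why: Appel bromination, in which bromide displaces the phosphonium-activated oxygen in an SN2 sense under neutral, cold conditions, so no cyclopropylcarbinyl cation forms and the ring should stay closed.

Step 4
Reactants: 6 (1S,2S)-1-(bromomethyl)-2-butylcyclopropane; 7 (5-chloropent-1-yn-1-yl)trimethylsilane
Product: 9 {6-[(1S,2S)-2-butylcyclopropyl]hex-1-yn-1-yl}trimethylsilane, via Grignard reagent 8 (not isolated)
Conditions: 7, Mg, THF, reflux; then 6, Li2CuCl4 (3 mol %), NMP, THF, 0 °C to rt
Reagents that add atoms: none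
Why: Kochi-type copper-catalysed cross-coupling of an alkyl Grignard reagent with a primary bromide forms C10–C11; the displacement is SN2-like rather than radical, so the cyclopropylmethyl unit should couple without opening, and the silyl cap removes the acidic alkyne proton.

Step 5
Reactants: 9 {6-[(1S,2S)-2-butylcyclopropyl]hex-1-yn-1-yl}trimethylsilane
Product: 10 (1S,2S)-1-butyl-2-(hex-5-yn-1-yl)cyclopropane
Conditions: K2CO3 (cat.), MeOH, rt
Reagents that add atoms: none
Why: Base-catalysed methanolysis of the C(sp)–Si bond (protodesilylation of an alkynylsilane), which is mild and affects nothing else in the molecule.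

Step 6
Reactants: 11 2,3-O-isopropylidene-D-erythronolactone
Product: 12 2,3-O-isopropylidene-D-erythrofuranose (anomeric mixture)
Conditions: i-Bu2AlH, CH2Cl2, −78 °C; aq. KNaC4H4O6
Reagents that add atoms: none
Why: Partial reduction of a lactone: the tetrahedral adduct persists at −78 °C, so reduction stops at the lactol and the two acetonide-bearing stereocentres (future C3 and C4) are kept.

Step 7
Reactants: 12 2,3-O-isopropylidene-D-erythrofuranose
Product: 13 [(4R,5S)-5-ethenyl-2,2-dimethyl-1,3-dioxolan-4-yl]methanol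
Conditions: MePPh3Br, KOt-Bu, THF, 0 °C to rt
Reagents that add atoms: methyltriphenylphosphonium bromide, C[P+](c1ccccc1)(c1ccccc1)c1ccccc1.[Br-]
Why: Wittig methylenation of the hydroxy aldehyde in equilibrium with the lactol masks the future C2 carbonyl as a vinyl group and frees the primary hydroxyl on the future C5.

Step 8
Reactants: 13 [(4R,5S)-5-ethenyl-2,2-dimethyl-1,3-dioxolan-4-yl]methanol
Product: 14 [(4R,5S)-5-ethenyl-2,2-dimethyl-1,3-dioxolan-4-yl]methyl trifluoromethanesulfonate
Conditions: Tf2O, pyridine, CH2Cl2, −20 °C; cold aqueous wash, used without storage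
Reagents that add atoms: trifluoromethanesulfonic anhydride, O=S(=O)(OS(=O)(=O)C(F)(F)F)C(F)(F)F
Why: O-Sulfonylation of a primary alcohol gives a leaving group reactive enough to overcome the retarding effect of the β-oxygen in the following substitution.

Step 9
Reactants: 10 (1S,2S)-1-butyl-2-(hex-5-yn-1-yl)cyclopropane; 14 [(4R,5S)-5-ethenyl-2,2-dimethyl-1,3-dioxolan-4-yl]methyl trifluoromethanesulfonate
Product: 16 (4R,5S)-4-{7-[(1S,2S)-2-butylcyclopropyl]hept-2-yn-1-yl}-5-ethenyl-2,2-dimethyl-1,3-dioxolane, via lithium acetylide 15 (not isolated)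
Conditions: 10, n-BuLi, THF, −78 °C; DMPU; then 14, −78 to −20 °C
Reagents that add atoms: none
Why: SN2 alkylation of a lithium acetylide with a primary, carbohydrate-derived triflate in THF/DMPU forms C5–C6 at a CH2 carbon, so no stereocentre is touched and the low temperature disfavours elimination.

Step 10
Reactants: 16 (4R,5S)-4-{7-[(1S,2S)-2-butylcyclopropyl]hept-2-yn-1-yl}-5-ethenyl-2,2-dimethyl-1,3-dioxolane
Product: 17 (3S,4R)-11-[(1S,2S)-2-butylcyclopropyl]undec-1-en-6-yne-3,4-diol
Conditions: AcOH/H2O (4:1), 45 °C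
Reagents that add atoms: none
Why: Acid-catalysed acetal hydrolysis is done at the stable alkene stage, so the sensitive aldehyde made next never meets acid; alkyne, vinyl group and dialkylcyclopropane tolerate aqueous acetic acid.

Step 11
Reactants: 17 (3S,4R)-11-[(1S,2S)-2-butylcyclopropyl]undec-1-en-6-yne-3,4-diol
Product: 18 (2R,3R)-10-[(1S,2S)-2-butylcyclopropyl]-2,3-dihydroxydec-5-ynal
Conditions: O3, CH2Cl2/MeOH (5:1), −78 °C, Sudan Red 7B as end-point indicator; Me2S, −78 °C to rt; water wash, used at once
Reagents that add atoms: ozone, [O-][O+]=O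
Why: Ozonolysis with reductive work-up: ozone attacks the terminal alkene far faster than a dialkyl alkyne, the conditions are neutral so the α-centre is not enolised, and the water wash removes formaldehyde, which would otherwise compete in the next step.

Step 12
Reactants: 18 (2R,3R)-10-[(1S,2S)-2-butylcyclopropyl]-2,3-dihydroxydec-5-ynal; 19 bis(4-methoxyphenyl)methanamine; 20 (E)-2-phenylethenylboronic acid
Product: 23 (1E,3S,4S,5R)-3-{[bis(4-methoxyphenyl)methyl]amino}-12-[(1S,2S)-2-butylcyclopropyl]-1-phenyldodec-1-en-7-yne-4,5-diol, via imine 21 (not isolated), via iminium boronate 22 (not isolated)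
Conditions: 19 (1.0 equiv), 20 (1.1 equiv), EtOH, rt, 24–48 h
Reagents that add atoms: none
Why: This is the Petasis borono-Mannich reaction of an α-hydroxy aldehyde, the established route to anti 1,2-amino alcohols: 18 and 19 condense to imine 21 (C2–N), and boronic acid 20 binds the hydroxyl next to the C=N bond while its proton passes to nitrogen, giving the tetracoordinate iminium boronate 22. The styryl group then migrates from boron to the iminium carbon inside this complex, forming C1–C2 irreversibly, and hydrolysis of the borate releases 23. No ring is closed. The one new stereocentre, sphingoid C2 (C3 of 23, S), is controlled by the neighbouring carbinol centre: transfer occurs in the conformer that keeps allylic 1,3-strain about the C=N bond lowest, so the alkenyl group reaches the face that places nitrogen anti to the adjacent oxygen. The step needs chemoselective addition to C=N only, which is secured because a neutral boronic acid becomes nucleophilic only as the boronate held beside the iminium ion, and it needs retention of the E geometry of the migrating group, which is inherent to the intramolecular transfer. The alkyne, the cyclopropane and the second hydroxyl are inert under these neutral, metal-free conditions, and the bulky benzhydryl-type group on nitrogen blocks a second coupling of the secondary amine.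

Step 13
Reactants: 23 (1E,3S,4S,5R)-3-{[bis(4-methoxyphenyl)methyl]amino}-12-[(1S,2S)-2-butylcyclopropyl]-1-phenyldodec-1-en-7-yne-4,5-diol
Product: 25 (2S,3S,4R)-2-{[bis(4-methoxyphenyl)methyl]amino}-11-[(1S,2S)-2-butylcyclopropyl]undec-6-yne-1,3,4-triol, via amino aldehyde 24 (not isolated)
Conditions: CF3CO2H (1.5 equiv), CH2Cl2/MeOH (1:1), −78 °C, O3 (metered until 23 is consumed); then NaBH4, −78 to 0 °C; aqueous work-up
Reagents that add atoms: ozone, [O-][O+]=O
Why: Ozonolysis with NaBH4 work-up: with nitrogen blocked as its ammonium salt the styryl C=C bond is the most ozone-reactive site, ahead of the dialkyl alkyne and the anisyl rings, and immediate cold hydride reduction turns the configurationally labile 24 into the C1 alcohol without loss of C2.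

Step 14
Reactants: 25 (2S,3S,4R)-2-{[bis(4-methoxyphenyl)methyl]amino}-11-[(1S,2S)-2-butylcyclopropyl]undec-6-yne-1,3,4-triol
Product: 26 (2S,3S,4R,6E)-2-amino-11-[(1S,2S)-2-butylcyclopropyl]undec-6-ene-1,3,4-triol
Conditions: Na, NH3(l)/THF, −78 to −33 °C; NH4Cl
Reagents that add atoms: none
Why: Dissolving-metal reduction: stepwise electron and proton transfer to the alkyne runs through the more stable trans vinyl species and gives the 6E alkene, while electron transfer into the benzhydryl-type substituent breaks its benzylic C–N bond; the isolated dialkylcyclopropane and all stereocentres are unaffected.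

Step 15
Reactants: 27 pentacosanoic acid; 28 (4R)-4-benzyl-1,3-oxazolidin-2-one
Product: 30 (4R)-4-benzyl-3-pentacosanoyl-1,3-oxazolidin-2-one, via mixed pivalic anhydride 29 (not isolated)
Conditions: t-BuCOCl, Et3N, THF, 0 °C to rt; then 28, LiCl, rt
Reagents that add atoms: none
Why: N-Acylation of an oxazolidinone through a mixed anhydride, in which the hindered pivaloyl carbonyl directs attack to the fatty acyl carbonyl.

Step 16
Reactants: 30 (4R)-4-benzyl-3-pentacosanoyl-1,3-oxazolidin-2-one
Product: 32 (4R)-4-benzyl-3-[(2R)-2-hydroxypentacosanoyl]-1,3-oxazolidin-2-one, via sodium enolate 31 (not isolated)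
Conditions: NaN(SiMe3)2, THF, −78 °C; 2-(benzenesulfonyl)-3-phenyloxaziridine, −78 °C; AcOH
Reagents that add atoms: 2-(benzenesulfonyl)-3-phenyloxaziridine, O=S(=O)(N1OC1c1ccccc1)c1ccccc1
Why: Evans-type asymmetric enolate hydroxylation with a Davis oxaziridine: the chelated Z enolate 31 takes up oxygen on the face opposite the benzyl group, which with the (R)-auxiliary sets C2′ as R.

Step 17
Reactants: 32 (4R)-4-benzyl-3-[(2R)-2-hydroxypentacosanoyl]-1,3-oxazolidin-2-one
Product: 34 (2R)-2-hydroxypentacosanoic acid, via peroxy acid 33 (not isolated)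
Conditions: LiOH, H2O2, THF/H2O (3:1), 0 °C; aq. Na2SO3; aq. HCl
Reagents that add atoms: hydrogen peroxide, OO
Why: Hydroperoxide-mediated cleavage of an N-acyl oxazolidinone attacks the exocyclic carbonyl selectively and is too weakly basic to racemise C2′; sulfite reduces 33 to the acid and the auxiliary is recovered.

Step 18
Reactants: 26 (2S,3S,4R,6E)-2-amino-11-[(1S,2S)-2-butylcyclopropyl]undec-6-ene-1,3,4-triol; 34 (2R)-2-hydroxypentacosanoic acid
Product: 36 (2R)-N-{(2S,3S,4R,6E)-11-[(1S,2S)-2-butylcyclopropyl]-1,3,4-trihydroxyundec-6-en-2-yl}-2-hydroxypentacosanamide, via benzotriazolyl ester 35 (not isolated)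
Conditions: EDC·HCl, HOBt, THF/CH2Cl2, 40 °C
Reagents that add atoms: none
Why: Carbodiimide/HOBt amide coupling, in which the primary amine outcompetes all hydroxyl groups for the mild active ester 35, as is usual for N-acylation of unprotected phytosphingosine-type bases with free 2-hydroxy acids.

Compound list
1 | (R)-1,2-epoxyhexane | CCCC[C@@H]1CO1 | starting material
2 | triethyl phosphonoacetate | CCOC(=O)CP(=O)(OCC)OCC | starting material
3 | lithiated triethyl phosphonoacetate | [Li+].CCOC(=O)[CH-]P(=O)(OCC)OCC | intermediate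
4 | ethyl (1S,2S)-2-butylcyclopropane-1-carboxylate | CCOC(=O)[C@H]1C[C@@H]1CCCC | intermediate
5 | [(1S,2S)-2-butylcyclopropyl]methanol | OC[C@H]1C[C@@H]1CCCC | intermediate
6 | (1S,2S)-1-(bromomethyl)-2-butylcyclopropane | BrC[C@H]1C[C@@H]1CCCC | intermediate
7 | (5-chloropent-1-yn-1-yl)trimethylsilane | C[Si](C)(C)C#CCCCCl | starting material
8 | [5-(trimethylsilyl)pent-4-yn-1-yl]magnesium chloride | C[Si](C)(C)C#CCCC[Mg]Cl | intermediate
9 | {6-[(1S,2S)-2-butylcyclopropyl]hex-1-yn-1-yl}trimethylsilane | C[Si](C)(C)C#CCCCC[C@H]1C[C@@H]1CCCC | intermediate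
10 | (1S,2S)-1-butyl-2-(hex-5-yn-1-yl)cyclopropane | C#CCCCC[C@H]1C[C@@H]1CCCC | intermediate
11 | 2,3-O-isopropylidene-D-erythronolactone | O=C1[C@@H]2OC(C)(C)O[C@@H]2CO1 | starting material
12 | 2,3-O-isopropylidene-D-erythrofuranose (anomeric mixture) | OC1[C@@H]2OC(C)(C)O[C@@H]2CO1 | intermediate
13 | [(4R,5S)-5-ethenyl-2,2-dimethyl-1,3-dioxolan-4-yl]methanol | C=C[C@@H]1OC(C)(C)O[C@@H]1CO | intermediate
14 | [(4R,5S)-5-ethenyl-2,2-dimethyl-1,3-dioxolan-4-yl]methyl trifluoromethanesulfonate | C=C[C@@H]1OC(C)(C)O[C@@H]1COS(=O)(=O)C(F)(F)F | intermediate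
15 | lithium acetylide of 10 | [Li+].[C-]#CCCCC[C@H]1C[C@@H]1CCCC | intermediate
16 | (4R,5S)-4-{7-[(1S,2S)-2-butylcyclopropyl]hept-2-yn-1-yl}-5-ethenyl-2,2-dimethyl-1,3-dioxolane | C=C[C@@H]1OC(C)(C)O[C@@H]1CC#CCCCC[C@H]2C[C@@H]2CCCC | intermediate
17 | (3S,4R)-11-[(1S,2S)-2-butylcyclopropyl]undec-1-en-6-yne-3,4-diol | C=C[C@H](O)[C@H](O)CC#CCCCC[C@H]1C[C@@H]1CCCC | intermediate
18 | (2R,3R)-10-[(1S,2S)-2-butylcyclopropyl]-2,3-dihydroxydec-5-ynal | O=C[C@H](O)[C@H](O)CC#CCCCC[C@H]1C[C@@H]1CCCC | intermediate
19 | bis(4-methoxyphenyl)methanamine | COc1ccc(cc1)C(N)c1ccc(OC)cc1 | starting material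
20 | (E)-2-phenylethenylboronic acid | OB(O)/C=C/c1ccccc1 | starting material
21 | (E)-N-[bis(4-methoxyphenyl)methyl]imine of 18 | COc1ccc(cc1)C(/N=C/[C@H](O)[C@H](O)CC#CCCCC[C@H]2C[C@@H]2CCCC)c3ccc(OC)cc3 | intermediate
22 | zwitterionic iminium boronate from 21 and 20 (boron on the α-oxygen) | COc1ccc(cc1)C([NH+]=C[C@H](O[B-](O)(O)/C=C/c2ccccc2)[C@H](O)CC#CCCCC[C@H]3C[C@@H]3CCCC)c4ccc(OC)cc4 | intermediate
23 | (1E,3S,4S,5R)-3-{[bis(4-methoxyphenyl)methyl]amino}-12-[(1S,2S)-2-butylcyclopropyl]-1-phenyldodec-1-en-7-yne-4,5-diol | COc1ccc(cc1)C(N[C@@H](/C=C/c2ccccc2)[C@H](O)[C@H](O)CC#CCCCC[C@H]3C[C@@H]3CCCC)c4ccc(OC)cc4 | intermediate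
24 | (2R,3S,4R)-2-{[bis(4-methoxyphenyl)methyl]amino}-11-[(1S,2S)-2-butylcyclopropyl]-3,4-dihydroxyundec-6-ynal (present as its trifluoroacetate salt) | COc1ccc(cc1)C(N[C@@H](C=O)[C@H](O)[C@H](O)CC#CCCCC[C@H]2C[C@@H]2CCCC)c3ccc(OC)cc3 | intermediate
25 | (2S,3S,4R)-2-{[bis(4-methoxyphenyl)methyl]amino}-11-[(1S,2S)-2-butylcyclopropyl]undec-6-yne-1,3,4-triol | COc1ccc(cc1)C(N[C@@H](CO)[C@H](O)[C@H](O)CC#CCCCC[C@H]2C[C@@H]2CCCC)c3ccc(OC)cc3 | intermediate
26 | (2S,3S,4R,6E)-2-amino-11-[(1S,2S)-2-butylcyclopropyl]undec-6-ene-1,3,4-triol | N[C@@H](CO)[C@H](O)[C@H](O)C/C=C/CCCC[C@H]1C[C@@H]1CCCC | intermediate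
27 | pentacosanoic acid | CCCCCCCCCCCCCCCCCCCCCCCCC(=O)O | starting material
28 | (4R)-4-benzyl-1,3-oxazolidin-2-one | O=C1N[C@H](Cc2ccccc2)CO1 | starting material
29 | pentacosanoic pivalic anhydride | CCCCCCCCCCCCCCCCCCCCCCCCC(=O)OC(=O)C(C)(C)C | intermediate
30 | (4R)-4-benzyl-3-pentacosanoyl-1,3-oxazolidin-2-one | CCCCCCCCCCCCCCCCCCCCCCCCC(=O)N1[C@H](Cc2ccccc2)COC1=O | intermediate
31 | sodium (Z)-enolate of 30 | CCCCCCCCCCCCCCCCCCCCCCC/C=C(\[O-])N1[C@H](Cc2ccccc2)COC1=O.[Na+] | intermediate
32 | (4R)-4-benzyl-3-[(2R)-2-hydroxypentacosanoyl]-1,3-oxazolidin-2-one | CCCCCCCCCCCCCCCCCCCCCCC[C@@H](O)C(=O)N1[C@H](Cc2ccccc2)COC1=O | intermediate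
33 | (2R)-2-hydroxypentacosaneperoxoic acid | CCCCCCCCCCCCCCCCCCCCCCC[C@@H](O)C(=O)OO | intermediate
34 | (2R)-2-hydroxypentacosanoic acid | CCCCCCCCCCCCCCCCCCCCCCC[C@@H](O)C(=O)O | intermediate
35 | benzotriazol-1-yl (2R)-2-hydroxypentacosanoate | CCCCCCCCCCCCCCCCCCCCCCC[C@@H](O)C(=O)On1nnc2ccccc12 | intermediate
36 | (2R)-N-{(2S,3S,4R,6E)-11-[(1S,2S)-2-butylcyclopropyl]-1,3,4-trihydroxyundec-6-en-2-yl}-2-hydroxypentacosanamide (CNP0280669.1) | CCCCCCCCCCCCCCCCCCCCCCC[C@@H](O)C(=O)N[C@@H](CO)[C@H](O)[C@H](O)C/C=C/CCCC[C@H]1C[C@@H]1CCCC | target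

Total step count: 18. Longest linear sequence: 12 steps (steps 1–5, 9–14 and 18).

Steps most likely to fail

**Step 14.** Two reductive events are asked of one operation. Electron transfer may stop after the alkyne, leaving the C–N bond of the electron-rich benzhydryl-type group intact. It may also begin to reduce the anisyl rings before that bond fragments.

The fallback sets out from 25 and separates the two events without any dissolving metal. The homopropargylic C4 hydroxyl directs a trans-hydroalumination of the alkyne with LiAlH4 in THF/diglyme at about 130 °C. After hydrolysis this gives (2S,3S,4R,6E)-2-{[bis(4-methoxyphenyl)methyl]amino}-11-[(1S,2S)-2-butylcyclopropyl]undec-6-ene-1,3,4-triol F1. Acidolysis of the N-substituent with CF3CO2H and anisole in CH2Cl2 at 0 °C (SN1 release of the stabilised diarylmethyl cation, trapped by anisole) then leads back to the route at 26.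

**Step 13.** Ozone may attack the anisyl rings, the benzhydrylic position next to nitrogen or the alkyne in competition with the styryl double bond. C2 may also lose its configuration by enolisation before the hydride arrives.

The fallback sets out from 23 and removes the oxidisable N-substituent first. CF3CO2H and anisole in CH2Cl2 give (1E,3S,4S,5R)-3-amino-12-[(1S,2S)-2-butylcyclopropyl]-1-phenyldodec-1-en-7-yne-4,5-diol F2. Its primary ammonium trifluoroacetate carries no electron-rich arene. Ozonolysis of this salt with NaBH4 work-up gives (2S,3S,4R)-2-amino-11-[(1S,2S)-2-butylcyclopropyl]undec-6-yne-1,3,4-triol F3. Na in NH3/THF, which now has only the alkyne to reduce, brings the material back at 26.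

**Step 11.** Several things can degrade the feed of the key step:
- over-oxidation at the alkyne;
- fragmentation next to the free allylic hydroxyl during ozonolysis;
- self-condensation of the unprotected aldehyde during work-up;
- carry-over of formaldehyde into the coupling.

The fallback sets out from 16 and changes both the oxidant and the order of events. Lemieux–Johnson cleavage of the vinyl group (catalytic OsO4, NaIO4, 2,6-lutidine, dioxane/H2O), which spares alkynes, gives the purifiable aldehyde (4R,5R)-5-{7-[(1S,2S)-2-butylcyclopropyl]hept-2-yn-1-yl}-2,2-dimethyl-1,3-dioxolane-4-carbaldehyde F4. Brief hydrolysis with CF3CO2H/H2O (9:1) at 0 °C and evaporation release the diol just before use, rejoining the route at 18.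

Further compounds
F1 | step 14 | (2S,3S,4R,6E)-2-{[bis(4-methoxyphenyl)methyl]amino}-11-[(1S,2S)-2-butylcyclopropyl]undec-6-ene-1,3,4-triol | COc1ccc(cc1)C(N[C@@H](CO)[C@H](O)[C@H](O)C/C=C/CCCC[C@H]2C[C@@H]2CCCC)c3ccc(OC)cc3
F2 | step 13 | (1E,3S,4S,5R)-3-amino-12-[(1S,2S)-2-butylcyclopropyl]-1-phenyldodec-1-en-7-yne-4,5-diol | N[C@@H](/C=C/c1ccccc1)[C@H](O)[C@H](O)CC#CCCCC[C@H]2C[C@@H]2CCCC
F3 | step 13 | (2S,3S,4R)-2-amino-11-[(1S,2S)-2-butylcyclopropyl]undec-6-yne-1,3,4-triol | N[C@@H](CO)[C@H](O)[C@H](O)CC#CCCCC[C@H]1C[C@@H]1CCCC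
F4 | step 11 | (4R,5R)-5-{7-[(1S,2S)-2-butylcyclopropyl]hept-2-yn-1-yl}-2,2-dimethyl-1,3-dioxolane-4-carbaldehyde | O=C[C@@H]1OC(C)(C)O[C@@H]1CC#CCCCC[C@H]2C[C@@H]2CCCC
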